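**Strategy.** The 1,2-dioxane (O1, O2, C3–C6) is disconnected at C5–C6 and O2–C3. Two features are used: ketal carbon C6 is at the carboxylic acid oxidation level, and C3 lies β to the side-chain carboxyl. In one flask a trimethyl ortho ester of the enyne acid is allylated at C6 by the γ-carbon of a 3-silyl pent-4-enoate (C5–C6), the resulting ketal takes up hydrogen peroxide, and the tethered hydroperoxide closes onto C3 by catalyst-controlled 6-exo oxa-Michael addition once the alkene has moved into conjugation (O2–C3). The precursors are ortho ester 7, racemic allylsilane 11 and hydrogen peroxide; neither resembles the ring.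

Key step: step 5

Remark on the chemistry: the L-tert-leucine-derived iminophosphorane–thiourea catalyst is assumed, by analogy with its use for alcohol nucleophiles, to direct the peroxide to the Si face of C3 (giving 3S). If the sense proves opposite, the D-tert-leucine-derived antipode replaces it under the same conditions.

**Step 1**
Reactants: 1 undec-1-yne
Product: 3 (E)-1-iodoundec-1-ene, via alkenylzirconocene chloride 2 (not isolated)
Conditions: Cp2Zr(H)Cl (tetravalent zirconium), THF, rt; then I2, 0 °C
Reagents that add atoms: iodine (II)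
Why: Hydrozirconation adds Zr–H syn and anti-Markovnikov to the terminal alkyne, and iodinolysis of the C–Zr bond goes with retention, so the (E)-alkenyl iodide should result.

**Step 2**
Reactants: 4 hex-5-ynenitrile
Product: 6 6,6,6-trimethoxyhex-1-yne, via imidate hydrochloride 5 (not isolated)
Conditions: HCl (g), MeOH (1.1 equiv), Et2O, 0 °C; then MeOH, hexane, rt
Reagents that add atoms: methanol (CO)
Why: Pinner reaction: the nitrile gives the imidate salt, whose alcoholysis with excess methanol should give the trimethyl ortho ester; the terminal alkyne is inert.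

**Step 3**
Reactants: 6 6,6,6-trimethoxyhex-1-yne; 3 (E)-1-iodoundec-1-ene
Product: 7 (E)-1,1,1-trimethoxyheptadec-7-en-5-yne
Conditions: PdCl2(PPh3)2 (divalent palladium, 2 mol %), CuI (monovalent copper, 4 mol %), Et3N, THF, rt
Reagents that add atoms: none
Why: Sonogashira coupling joins the sp and sp2 carbons with retention of the (E)-geometry; the ortho ester tolerates the basic, anhydrous medium.

**Step 4**
Reactants: 8 (E)-3-(trimethylsilyl)prop-2-en-1-ol
Product: 11 methyl 3-(trimethylsilyl)pent-4-enoate (racemic), via mixed ortho ester 9 (not isolated), via ketene acetal 10 (not isolated)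
Conditions: MeC(OMe)3, EtCO2H (cat.), 110–140 °C, MeOH distilled off
Reagents that add atoms: trimethyl orthoacetate (CC(OC)(OC)OC)
Why: Johnson–Claisen rearrangement: alkoxy exchange and loss of methanol give ketene acetal 10, whose [3,3]-shift places silicon on C3 of the pentenoate; the stereocentre is formed racemic and is destroyed in step 5.

**Step 5**
Reactants: 7 (E)-1,1,1-trimethoxyheptadec-7-en-5-yne; 11 methyl 3-(trimethylsilyl)pent-4-enoate
Product: 15 methyl 2-[(3S,6RS)-6-[(E)-hexadec-6-en-4-yn-1-yl]-6-methoxy-1,2-dioxan-3-yl]acetate, via dimethyl ketal 12 (not isolated), via hydroperoxy ketal 13 (not isolated), via conjugated hydroperoxy ketal 14 (not isolated)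
Conditions: Me3SiOTf (5 mol %), CH2Cl2, −78 °C; then H2O2 (anhydrous, in Et2O, 1.5 equiv), MeOH, −20 to 0 °C; solvent switch to toluene; then (S)-tBuCH[NHC(S)NH-3,5-(CF3)2C6H3]CH2N=P(C6H4-4-OMe)3 (12 mol %), 0 °C to rt
Reagents that add atoms: hydrogen peroxide (OO)
Why: Stage 1 is a silyl-triflate-catalysed Hosomi–Sakurai reaction: ortho ester 7 ionises to a dialkoxycarbenium ion that is attacked by the γ-carbon of allylsilane 11 (SE2′ through the β-silyl cation), forming C5–C6 and the (E)-alkene of 12; the ortho ester ionises far more readily than the product ketal or the ester, which should secure mono-alkylation. Stage 2 is the known acid-catalysed exchange of one ketal methoxy group for hydrogen peroxide, giving α-methoxy hydroperoxide 13. Stage 3 is the base-catalysed hydroperoxide oxa-Michael cyclisation known for 1,2-dioxane-3-acetates, run here with a bifunctional iminophosphorane–thiourea superbase, a catalyst class established for enantioselective intramolecular oxa-Michael additions of alcohols to α,β-unsaturated esters; the base equilibrates 13 with conjugated ester 14 and only 14 can cyclise (Curtin–Hammett funnel). The ring closes in the 6-exo-trig mode, forming O2–C3. C3 is set by the catalyst (peroxide anion paired with the protonated iminophosphorane, ester carbonyl held by the thiourea, attack on the Si face gives 3S), while C6 is not controlled here and is corrected in step 6. The step needs chemoselective ionisation (ortho ester over ketal), γ-regioselectivity (directed by silicon) and exo ring closure (fixed by the tether length).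

**Step 6**
Reactants: 15 methyl 2-[(3S,6RS)-6-[(E)-hexadec-6-en-4-yn-1-yl]-6-methoxy-1,2-dioxan-3-yl]acetate
Product: 16 methyl 2-[(3S,6R)-6-[(E)-hexadec-6-en-4-yn-1-yl]-6-methoxy-1,2-dioxan-3-yl]acetate
Conditions: (1S)-(+)-10-camphorsulfonic acid (10 mol %), MeOH, 0 °C to rt
Reagents that add atoms: methanol (CO)
Why: Acid-catalysed transketalisation: reversible ionisation to the ring peroxycarbenium ion and axial return of methanol should converge on the anomerically stabilised isomer with axial OMe and both carbon substituents equatorial, which is 6R for 3S; C3 is not touched.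

**Step 7**
Reactants: 16 methyl 2-[(3S,6R)-6-[(E)-hexadec-6-en-4-yn-1-yl]-6-methoxy-1,2-dioxan-3-yl]acetate
Product: 17 2-[(3S,6R)-6-[(E)-hexadec-6-en-4-yn-1-yl]-6-methoxy-1,2-dioxan-3-yl]acetic acid (CNP0298534.1)
Conditions: LiOH·H2O, THF/H2O, 0 °C; then aq. HCl to pH 4
Reagents that add atoms: lithium hydroxide ([Li+].[OH-])
Why: Saponification at 0 °C should be faster than α-deprotonation of the β-peroxy ester, so C3 and the O–O bond stay intact; the peroxyketal is stable to base.

**Compound list**

1 | undec-1-yne | C#CCCCCCCCCC | starting material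
2 | chloro[(E)-undec-1-en-1-yl]bis(cyclopentadienyl)zirconium | CCCCCCCCC/C=C/[Zr](Cl)(C1C=CC=C1)C1C=CC=C1 | intermediate
3 | (E)-1-iodoundec-1-ene | CCCCCCCCC/C=C/I | intermediate
4 | hex-5-ynenitrile | C#CCCCC#N | starting material
5 | methyl hex-5-ynimidate hydrochloride | C#CCCCC(=[NH2+])OC.[Cl-] | intermediate
6 | 6,6,6-trimethoxyhex-1-yne | C#CCCCC(OC)(OC)OC | intermediate
7 | (E)-1,1,1-trimethoxyheptadec-7-en-5-yne | CCCCCCCCC/C=C/C#CCCCC(OC)(OC)OC | intermediate
8 | (E)-3-(trimethylsilyl)prop-2-en-1-ol | C[Si](C)(C)/C=C/CO | starting material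
9 | trimethyl{(E)-3-[(1,1-dimethoxyethyl)oxy]prop-1-en-1-yl}silane | CC(OC)(OC)OC/C=C/[Si](C)(C)C | intermediate
10 | trimethyl{(E)-3-[(1-methoxyethenyl)oxy]prop-1-en-1-yl}silane | C=C(OC)OC/C=C/[Si](C)(C)C | intermediate
11 | methyl 3-(trimethylsilyl)pent-4-enoate (racemic) | COC(=O)CC(C=C)[Si](C)(C)C | intermediate
12 | methyl (3E,12E)-6,6-dimethoxydocosa-3,12-dien-10-ynoate | CCCCCCCCC/C=C/C#CCCCC(OC)(OC)C/C=C/CC(=O)OC | intermediate
13 | methyl (3E,12E)-6-hydroperoxy-6-methoxydocosa-3,12-dien-10-ynoate (racemic) | CCCCCCCCC/C=C/C#CCCCC(OC)(OO)C/C=C/CC(=O)OC | intermediate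
14 | methyl (2E,12E)-6-hydroperoxy-6-methoxydocosa-2,12-dien-10-ynoate (racemic) | CCCCCCCCC/C=C/C#CCCCC(OC)(OO)CC/C=C/C(=O)OC | intermediate
15 | methyl 2-[(3S,6RS)-6-[(E)-hexadec-6-en-4-yn-1-yl]-6-methoxy-1,2-dioxan-3-yl]acetate (C6 epimers) | CCCCCCCCC/C=C/C#CCCCC1(OC)CC[C@@H](CC(=O)OC)OO1 | intermediate
16 | methyl 2-[(3S,6R)-6-[(E)-hexadec-6-en-4-yn-1-yl]-6-methoxy-1,2-dioxan-3-yl]acetate | CCCCCCCCC/C=C/C#CCCC[C@]1(OC)CC[C@@H](CC(=O)OC)OO1 | intermediate
17 | 2-[(3S,6R)-6-[(E)-hexadec-6-en-4-yn-1-yl]-6-methoxy-1,2-dioxan-3-yl]acetic acid | CCCCCCCCC/C=C/C#CCCC[C@]1(OC)CC[C@@H](CC(=O)O)OO1 | target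

**Total step count:** 7. **Longest linear sequence:** 5 steps (steps 2, 3, 5, 6, 7 from hex-5-ynenitrile 4).

**Steps most likely to fail**

Step 5. What may go wrong: further ionisation of ketal 12 and a second allylation; exchange of both alkoxy groups by hydrogen peroxide; slow migration of the alkene into conjugation; quenching of the superbase by residual acid or hydrogen peroxide; low facial selectivity; base-induced Kornblum–DeLaMare fragmentation of the peroxide. The fallback is a stepwise carbonyl route of known reactions that sets out from 7 and comes back at 14 and then 15. Ortho ester 7 is hydrolysed with aqueous acetic acid to methyl (E)-heptadec-7-en-5-ynoate F1. MeNHOMe·HCl and iPrMgCl convert this into (E)-N-methoxy-N-methylheptadec-7-en-5-ynamide F2, which takes up 2-(1,3-dioxolan-2-yl)ethylmagnesium bromide to give (E)-1-(1,3-dioxolan-2-yl)nonadec-9-en-7-yn-3-one F3. Aqueous acid frees (E)-4-oxoicos-10-en-8-ynal F4, and an aldehyde-selective Wittig reaction with Ph3P=CHCO2Me should give methyl (2E,12E)-6-oxodocosa-2,12-dien-10-ynoate F5. Urea–hydrogen peroxide with an acid catalyst in methanol should convert the ketone into hydroperoxy ketal 14, which is cyclised separately with the same iminophosphorane catalyst to 15.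

Step 6. What may go wrong: acid-promoted loss of the ketal or Hock-type cleavage before the anomeric equilibrium is reached, or an equilibrium that leaves much 6S epimer. The fallback sets out from 15 and comes back at 16. The ketal is hydrolysed (pyridinium p-toluenesulfonate, wet acetone) to methyl 2-[(3S)-6-[(E)-hexadec-6-en-4-yn-1-yl]-6-hydroxy-1,2-dioxan-3-yl]acetate F6, a peroxy hemiketal that equilibrates at C6 by ring–chain tautomerism without added acid. O-Methylation with MeOTf and 2,6-di-tert-butyl-4-methylpyridine at low temperature should then trap the anomerically preferred axial hydroxyl as 16, replacing acid anomerisation by alkylation under basic conditions.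

Step 7. What may go wrong: hydroxide-induced retro-oxa-Michael opening (loss of the C3 configuration) or base-induced fragmentation of the peroxide during saponification. The fallback changes the ester strategy; it sets out from 11 and comes back at 17. Transesterification of 11 with allyl alcohol and Ti(OiPr)4 (tetravalent titanium) gives prop-2-en-1-yl 3-(trimethylsilyl)pent-4-enoate F7. Taken through steps 5 and 6 in place of 11, this should give prop-2-en-1-yl 2-[(3S,6RS)-6-[(E)-hexadec-6-en-4-yn-1-yl]-6-methoxy-1,2-dioxan-3-yl]acetate F8 and then prop-2-en-1-yl 2-[(3S,6R)-6-[(E)-hexadec-6-en-4-yn-1-yl]-6-methoxy-1,2-dioxan-3-yl]acetate F9. Neutral deallylation with Pd(PPh3)4 (zerovalent palladium) and morpholine then gives 17.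

**Further compounds**

F1 | step 5 | methyl (E)-heptadec-7-en-5-ynoate | CCCCCCCCC/C=C/C#CCCCC(=O)OC
F2 | step 5 | (E)-N-methoxy-N-methylheptadec-7-en-5-ynamide | CCCCCCCCC/C=C/C#CCCCC(=O)N(C)OC
F3 | step 5 | (E)-1-(1,3-dioxolan-2-yl)nonadec-9-en-7-yn-3-one | CCCCCCCCC/C=C/C#CCCCC(=O)CCC1OCCO1
F4 | step 5 | (E)-4-oxoicos-10-en-8-ynal | CCCCCCCCC/C=C/C#CCCCC(=O)CCC=O
F5 | step 5 | methyl (2E,12E)-6-oxodocosa-2,12-dien-10-ynoate | CCCCCCCCC/C=C/C#CCCCC(=O)CC/C=C/C(=O)OC
F6 | step 6 | methyl 2-[(3S)-6-[(E)-hexadec-6-en-4-yn-1-yl]-6-hydroxy-1,2-dioxan-3-yl]acetate | CCCCCCCCC/C=C/C#CCCCC1(O)CC[C@@H](CC(=O)OC)OO1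
F7 | step 7 | prop-2-en-1-yl 3-(trimethylsilyl)pent-4-enoate | C=CCOC(=O)CC(C=C)[Si](C)(C)C
F8 | step 7 | prop-2-en-1-yl 2-[(3S,6RS)-6-[(E)-hexadec-6-en-4-yn-1-yl]-6-methoxy-1,2-dioxan-3-yl]acetate | CCCCCCCCC/C=C/C#CCCCC1(OC)CC[C@@H](CC(=O)OCC=C)OO1
F9 | step 7 | prop-2-en-1-yl 2-[(3S,6R)-6-[(E)-hexadec-6-en-4-yn-1-yl]-6-methoxy-1,2-dioxan-3-yl]acetate | CCCCCCCCC/C=C/C#CCCC[C@]1(OC)CC[C@@H](CC(=O)OCC=C)OO1
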